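**Strategy.** The arylglycerol chain is cut at C7–C8, the bond between the benzylic carbinol carbon on ring A (the 4-hydroxy-3,5-dimethoxyphenyl ring) and the carbon carrying the ring B aryloxy oxygen. With C9 at the acyl level, the C7(OH)–C8(OAr)–C9 array is a glycolate aldol pattern, and its threo (7R,8R) relationship is the syn aldol. One Evans boron aldol therefore joins an (S)-4-benzyloxazolidinone aryloxyacetyl imide, which already carries ring B with its side chain as a methyl cinnamate, to acetyl-protected syringaldehyde and sets both stereocenters. A single hydride reduction then unveils C9–OH, the allylic alcohol and the phenol.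

Key step: step 3

Assumption: compounds 1, 3 and 4 are taken as catalogue chemicals, and C7, C8, C9 denote the carbinol carbon, the aryloxy-bearing carbon and the CH2OH carbon of the propane-1,3-diol chain.

**Step 1**
Reactants: 1 syringaldehyde (4-hydroxy-3,5-dimethoxybenzaldehyde)
Product: 2 4-formyl-2,6-dimethoxyphenyl acetate
Conditions: Ac2O, pyridine, DMAP (cat.), CH2Cl2, 0 °C → rt
Reagents that add atoms: acetic anhydride CC(=O)OC(C)=O
Why: O-acetylation (nucleophilic acyl substitution under DMAP catalysis) of the only nucleophilic site masks the acidic ring A phenol as an aryl acetate that should tolerate the boron aldol and is removed by hydride in step 4.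

**Step 2**
Reactants: 3 methyl (E)-sinapate; 4 (S)-4-benzyl-3-(2-chloroacetyl)oxazolidin-2-one
Product: 5 (S)-4-benzyl-3-(2-{2,6-dimethoxy-4-[(E)-3-methoxy-3-oxoprop-1-enyl]phenoxy}acetyl)oxazolidin-2-one
Conditions: K2CO3, MeCN, 60 °C
Reagents that add atoms: none
Why: Williamson ether synthesis, in which the phenol of 3, deprotonated by K2CO3, displaces chloride by SN2 from the carbonyl-activated CH2 of 4, the hindered 2,6-dimethoxyphenoxide being a poor acylation partner for the imide carbonyl; no stereocenter is touched.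

**Step 3**
Reactants: 5 (S)-4-benzyl-3-(2-{2,6-dimethoxy-4-[(E)-3-methoxy-3-oxoprop-1-enyl]phenoxy}acetyl)oxazolidin-2-one; 2 4-formyl-2,6-dimethoxyphenyl acetate
Product: 8 (S)-4-benzyl-3-[(2S,3R)-3-(4-acetoxy-3,5-dimethoxyphenyl)-2-{2,6-dimethoxy-4-[(E)-3-methoxy-3-oxoprop-1-enyl]phenoxy}-3-hydroxypropanoyl]oxazolidin-2-one, via Z-dibutylboron enolate 6 (not isolated), via dibutylboron aldolate 7 (not isolated)
Conditions: Bu2BOTf (1.2 equiv), iPr2NEt (1.4 equiv), CH2Cl2, −78 → 0 °C; then 2, −78 → 0 °C; pH 7 phosphate buffer, MeOH, 30% H2O2, 0 °C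
Reagents that add atoms: none
Why: Bu2BOTf and iPr2NEt enolise only the imide CH2 (C8) to the Z-dibutylboron enolate 6, which adds to the formyl carbon of 2 (C7) through a closed chair Zimmerman–Traxler transition state in which boron bridges the enolate and aldehyde oxygens. The closest known reaction type is the Evans boron syn-aldol of N-(alkoxyacetyl)- and N-(aryloxyacetyl)oxazolidinones with aromatic aldehydes. No ring is closed in the product; the six-membered boron chelate only organises the transition state and is cleaved in the oxidative work-up. C8 is set by the (S)-benzyl group of the auxiliary, which in the dipole-minimised enolate conformer blocks one enolate face so that the aldehyde bonds to the other (2S in acyl numbering, 8R after reduction), and C7 is set by the Z enolate geometry with the aryl group of 2 equatorial in the chair, which gives the 2,3-syn adduct (3R, later 7R). The step needs site-selective enolisation, syn over anti and one enolate face: the cinnamate of 5 has no enolisable hydrogen, 2 is non-enolisable and enters only after enolisation is complete, and the buffered peroxide work-up at 0 °C should spare the hindered aryl acetate.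

**Step 4**
Reactants: 8 (S)-4-benzyl-3-[(2S,3R)-3-(4-acetoxy-3,5-dimethoxyphenyl)-2-{2,6-dimethoxy-4-[(E)-3-methoxy-3-oxoprop-1-enyl]phenoxy}-3-hydroxypropanoyl]oxazolidin-2-one
Product: 9 (1R,2R)-1-(4-hydroxy-3,5-dimethoxyphenyl)-2-{4-[(E)-3-hydroxyprop-1-enyl]-2,6-dimethoxyphenoxy}propane-1,3-diol
Conditions: LiAlH4 (excess), THF, −40 → 0 °C; aq. KNaC4H4O6 work-up near pH 7
Reagents that add atoms: none
Why: Hydride reduction by LiAlH4 cleaves the exocyclic imide carbonyl to the C9 carbinol with release of the auxiliary, reduces the conjugated methyl ester 1,2 to the allylic alcohol at low temperature (the classical route from acetylated sinapate esters to sinapyl alcohol) and removes the aryl acetate, while C7 and C8 are not involved and should keep their configuration under the neutral work-up.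

**Compound list**
1 | syringaldehyde (4-hydroxy-3,5-dimethoxybenzaldehyde) | COc1cc(C=O)cc(OC)c1O | starting material
2 | 4-formyl-2,6-dimethoxyphenyl acetate | COc1cc(C=O)cc(OC)c1OC(C)=O | intermediate
3 | methyl (E)-sinapate, methyl (E)-3-(4-hydroxy-3,5-dimethoxyphenyl)prop-2-enoate | COC(=O)/C=C/c1cc(OC)c(O)c(OC)c1 | starting material
4 | (S)-4-benzyl-3-(2-chloroacetyl)oxazolidin-2-one | O=C(CCl)N1[C@@H](Cc2ccccc2)COC1=O | starting material
5 | (S)-4-benzyl-3-(2-{2,6-dimethoxy-4-[(E)-3-methoxy-3-oxoprop-1-enyl]phenoxy}acetyl)oxazolidin-2-one | COC(=O)/C=C/c1cc(OC)c(OCC(=O)N2[C@@H](Cc3ccccc3)COC2=O)c(OC)c1 | intermediate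
6 | Z-dibutylboron enolate of 5 (aryloxy and boryloxy groups cis) | COC(=O)/C=C/c1cc(OC)c(O/C=C(\OB(CCCC)CCCC)N2[C@@H](Cc3ccccc3)COC2=O)c(OC)c1 | intermediate (not isolated)
7 | dibutylboron aldolate of 8 (O-boryl at C7, 2S,3R) | CC(=O)Oc1c(OC)cc(cc1OC)[C@@H](OB(CCCC)CCCC)[C@@H](C(=O)N1[C@@H](Cc2ccccc2)COC1=O)Oc1c(OC)cc(/C=C/C(=O)OC)cc1OC | intermediate (not isolated)
8 | (S)-4-benzyl-3-[(2S,3R)-3-(4-acetoxy-3,5-dimethoxyphenyl)-2-{2,6-dimethoxy-4-[(E)-3-methoxy-3-oxoprop-1-enyl]phenoxy}-3-hydroxypropanoyl]oxazolidin-2-one | CC(=O)Oc1c(OC)cc(cc1OC)[C@@H](O)[C@@H](C(=O)N1[C@@H](Cc2ccccc2)COC1=O)Oc1c(OC)cc(/C=C/C(=O)OC)cc1OC | intermediate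
9 | (1R,2R)-1-(4-hydroxy-3,5-dimethoxyphenyl)-2-{4-[(E)-3-hydroxyprop-1-enyl]-2,6-dimethoxyphenoxy}propane-1,3-diol | COc1cc([C@@H](O)[C@@H](CO)Oc2c(OC)cc(/C=C/CO)cc2OC)cc(OC)c1O | target

**Step count.** Total: 4 steps. Longest linear sequence: 3 steps (3 → 5 → 8 → 9; the branch 1 → 2 → 8 → 9 is equally long).

**Steps most likely to fail**

Step 4 (global reduction). Conjugate hydride addition to the cinnamate, or hydroalumination of the cinnamyl alkoxide formed, would saturate the side-chain double bond. Attack at the ring carbonyl of the oxazolidinone would open the auxiliary instead of releasing C9. The fallback sets out from 8 and separates the two reductions. LiBH4 with MeOH (1 equiv) in THF at 0 °C, selective for the exocyclic imide carbonyl and the aryl acetate, should give methyl (E)-3-(4-{[(1R,2R)-1,3-dihydroxy-1-(4-hydroxy-3,5-dimethoxyphenyl)propan-2-yl]oxy}-3,5-dimethoxyphenyl)prop-2-enoate F1. iBu2AlH (DIBAL-H) in CH2Cl2–toluene at −78 °C then reduces the conjugated ester strictly 1,2, and the route is rejoined at 9.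

Step 2 (ether formation). Acyl transfer may compete with alkylation: attack of phenoxide or carbonate at the exocyclic imide carbonyl would cleave the auxiliary from 4 or from 5. The fallback sets out from 3 and builds the imide in the reverse order. Alkylation with tert-butyl bromoacetate (K2CO3, acetone, reflux) should give tert-butyl 2-{2,6-dimethoxy-4-[(E)-3-methoxy-3-oxoprop-1-enyl]phenoxy}acetate F2. CF3CO2H in CH2Cl2 then gives 2-{2,6-dimethoxy-4-[(E)-3-methoxy-3-oxoprop-1-enyl]phenoxy}acetic acid F3. Pivaloyl chloride and Et3N in THF at −20 °C form the mixed pivalic anhydride F4 (not isolated), which N-acylates (S)-4-benzyloxazolidin-2-one in the presence of LiCl, and the route is rejoined at 5.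

Step 3 (key aldol). The phenolic acetyl group may be lost, by acyl transfer to the boron aldolate, aminolysis or perhydrolysis in the work-up. The freed phenol would bind boron, slow the addition and give mixtures of acetate and phenol. The fallback sets out from 1 and changes the protecting-group plan to a silyl ether removed by fluoride. TBSCl and imidazole in DMF give 4-(tert-butyldimethylsilyloxy)-3,5-dimethoxybenzaldehyde F5. The boron enolate 6, made from 5 as in step 3, adds to it through the silyl-series dibutylboron aldolate F6 (not isolated) to give (S)-4-benzyl-3-[(2S,3R)-3-[4-(tert-butyldimethylsilyloxy)-3,5-dimethoxyphenyl]-2-{2,6-dimethoxy-4-[(E)-3-methoxy-3-oxoprop-1-enyl]phenoxy}-3-hydroxypropanoyl]oxazolidin-2-one F7. LiAlH4 as in step 4 should give (1R,2R)-1-[4-(tert-butyldimethylsilyloxy)-3,5-dimethoxyphenyl]-2-{4-[(E)-3-hydroxyprop-1-enyl]-2,6-dimethoxyphenoxy}propane-1,3-diol F8. Bu4NF buffered with AcOH in THF at 0 °C removes the silyl group, and the route is rejoined at 9.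

**Further compounds**
F1 | step 4 | methyl (E)-3-(4-{[(1R,2R)-1,3-dihydroxy-1-(4-hydroxy-3,5-dimethoxyphenyl)propan-2-yl]oxy}-3,5-dimethoxyphenyl)prop-2-enoate | COc1cc([C@@H](O)[C@@H](CO)Oc2c(OC)cc(/C=C/C(=O)OC)cc2OC)cc(OC)c1O
F2 | step 2 | tert-butyl 2-{2,6-dimethoxy-4-[(E)-3-methoxy-3-oxoprop-1-enyl]phenoxy}acetate | COC(=O)/C=C/c1cc(OC)c(OCC(=O)OC(C)(C)C)c(OC)c1
F3 | step 2 | 2-{2,6-dimethoxy-4-[(E)-3-methoxy-3-oxoprop-1-enyl]phenoxy}acetic acid | COC(=O)/C=C/c1cc(OC)c(OCC(=O)O)c(OC)c1
F4 | step 2 | mixed pivalic anhydride of F3 | COC(=O)/C=C/c1cc(OC)c(OCC(=O)OC(=O)C(C)(C)C)c(OC)c1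
F5 | step 3 | 4-(tert-butyldimethylsilyloxy)-3,5-dimethoxybenzaldehyde | COc1cc(C=O)cc(OC)c1O[Si](C)(C)C(C)(C)C
F6 | step 3 | dibutylboron aldolate of F7 | COc1cc(cc(OC)c1O[Si](C)(C)C(C)(C)C)[C@@H](OB(CCCC)CCCC)[C@@H](C(=O)N1[C@@H](Cc2ccccc2)COC1=O)Oc1c(OC)cc(/C=C/C(=O)OC)cc1OC
F7 | step 3 | (S)-4-benzyl-3-[(2S,3R)-3-[4-(tert-butyldimethylsilyloxy)-3,5-dimethoxyphenyl]-2-{2,6-dimethoxy-4-[(E)-3-methoxy-3-oxoprop-1-enyl]phenoxy}-3-hydroxypropanoyl]oxazolidin-2-one | COc1cc(cc(OC)c1O[Si](C)(C)C(C)(C)C)[C@@H](O)[C@@H](C(=O)N1[C@@H](Cc2ccccc2)COC1=O)Oc1c(OC)cc(/C=C/C(=O)OC)cc1OC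
F8 | step 3 | (1R,2R)-1-[4-(tert-butyldimethylsilyloxy)-3,5-dimethoxyphenyl]-2-{4-[(E)-3-hydroxyprop-1-enyl]-2,6-dimethoxyphenoxy}propane-1,3-diol | COc1cc([C@@H](O)[C@@H](CO)Oc2c(OC)cc(/C=C/CO)cc2OC)cc(OC)c1O[Si](C)(C)C(C)(C)C
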